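The route rests on one disconnection of the cyclohexane ring, at C6–C7 and C3a–C7a (numbering of the hexahydro-2-benzofuran-1(3H)-one core: C1 lactone carbonyl, O2, C3, C3a, C4, C5, C6, C7, C7a; side chain C1′–C3′ on C3). C7=C7a with C1 is a latent methacrylate and C3a=C4–C5=C6 a latent diene. An ester-tethered intramolecular Diels–Alder reaction, with the methacrylate held on O–C1′, closes the carbocycle and a δ-lactone in one operation and sets C7a, C3a and a C6 silyl group under control of C3 and C1′. The precursor is an acyclic silyl triene; the resulting allylsilane later delivers the C4 quaternary centre, and translactonisation gives the γ-lactone.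

Key step: step 6

Remark: in the Why lines atoms carry the target numbers given above; compounds 1, 4, 6, 10 and 13 are taken as commercially available, and the target is taken as the (3S,3aR,4S,7aS,1′S) enantiomer drawn.

Step 1
Reactants: 1 (2E)-3-methylpent-2-en-4-yn-1-ol
Product: 2 (2E,4E)-5-[dimethyl(phenyl)silyl]-3-methylpenta-2,4-dien-1-ol
Conditions: PhMe2SiH (1.1 equiv), Pt2[(CH2=CHSiMe2)2O]3 (0.1 mol%), P(t-Bu)3 (0.2 mol%), THF, 0 °C to rt
Reagents that add atoms: dimethyl(phenyl)silane, C[SiH](C)c1ccccc1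
Why: Platinum-catalysed syn hydrosilylation of the terminal alkyne should place silicon on the terminal carbon and give the E vinylsilane (future C5=C6), the bulky phosphine suppressing the internal isomer and the existing E trisubstituted alkene (future C3a=C4) staying untouched.

Step 2
Reactants: 2 (2E,4E)-5-[dimethyl(phenyl)silyl]-3-methylpenta-2,4-dien-1-ol
Product: 3 (2E,4E)-5-[dimethyl(phenyl)silyl]-3-methylpenta-2,4-dienal
Conditions: activated MnO2 (15 equiv), CH2Cl2, rt
Reagents that add atoms: none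
Why: Allylic oxidation with manganese dioxide should stop at the aldehyde and keep both alkene geometries.

Step 3
Reactants: 3 (2E,4E)-5-[dimethyl(phenyl)silyl]-3-methylpenta-2,4-dienal; 4 hydroxyacetone
Product: 5 (3S,4S,5E,7E)-8-[dimethyl(phenyl)silyl]-3,4-dihydroxy-6-methylocta-5,7-dien-2-one
Conditions: 4 (10 equiv), (S)-proline (30 mol%), DMSO, rt
Reagents that add atoms: none
Why: The proline-catalysed direct aldol reaction of hydroxyacetone proceeds through the E enamine at the hydroxylated carbon and a hydrogen-bonded chair transition state, which should set the anti diol with (3S,4S) configuration (future C1′ and C3) from (S)-proline.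

Step 4
Reactants: 5 anti diol ketone; 6 methacryloyl chloride
Product: 7 (3S,4S,5E,7E)-8-[dimethyl(phenyl)silyl]-4-hydroxy-6-methyl-2-oxoocta-5,7-dien-3-yl 2-methylprop-2-enoate
Conditions: 6 (1.05 equiv), Et3N (1.2 equiv), CH2Cl2, −78 °C
Reagents that add atoms: none
Why: The hydroxyl next to the ketone is the more acidic one and should be acylated first under amine base at low temperature (regioselective acylation of an α,β-dihydroxy ketone, analogous to the α-selective sulfonylation of 2,3-dihydroxy esters), which places the methacrylate on O–C1′ without touching a stereocentre.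

Step 5
Reactants: 7 mono-methacrylate
Product: 8 (3S,4S,5E,7E)-4-[(tert-butyldimethylsilyl)oxy]-8-[dimethyl(phenyl)silyl]-6-methyl-2-oxoocta-5,7-dien-3-yl 2-methylprop-2-enoate
Conditions: TBSOTf (1.3 equiv), 2,6-lutidine (2 equiv), CH2Cl2, −78 °C
Reagents that add atoms: tert-butyldimethylsilyl trifluoromethanesulfonate, CC(C)(C)[Si](C)(C)OS(=O)(=O)C(F)(F)F
Why: Silylation of the remaining allylic hydroxyl with a silyl triflate is fast at −78 °C, blocks acyl migration and installs the bulky group that later steers the cycloaddition.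

Step 6
Reactants: 8 TBS-protected triene methacrylate
Product: 9 (3S,4S,4aR,7R,8aS)-3-acetyl-4-[(tert-butyldimethylsilyl)oxy]-7-[dimethyl(phenyl)silyl]-5,8a-dimethyl-3,4,4a,7,8,8a-hexahydro-1H-isochromen-1-one
Conditions: toluene (0.01 M), BHT (0.2 equiv), 180 °C, sealed tube
Reagents that add atoms: none
Why: Thermal, concerted, suprafacial [4+2] cycloaddition (intramolecular Diels–Alder reaction) of the methacrylate C7=C7a with the diene C3a=C4–C5=C6 forms C6–C7 and C3a–C7a together; the closest known reaction type is the cyclisation of ester-tethered deca-1,7,9-trienoates (hexa-3,5-dienyl acrylates) to fused δ-lactones. The cyclohexene closes by the cycloaddition itself and the six-membered lactone (C1, O, C1′, C3, C3a, C7a) closes as the tether ring, cis-fused because the tether carbonyl is endo. C7a and C3a are fixed by the endo mode and the retained alkene geometries, and C6 by the E vinylsilane, whose silyl group ends cis to the C3a–C3 bond. The absolute sense comes from C3: the tether carbon C1′ must sit on the dienophile face, the OTBS group then points outward in the diene plane and H-3 lies below the C4 methyl, the arrangement of least allylic 1,3-strain. The step needs endo over exo closure and one diene face; the exo mode would put the methacrylate methyl over the C4 methyl and the other face would press OTBS against that methyl. BHT and high dilution should hold back polymerisation of the methacrylate.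

Step 7
Reactants: 9 cis-fused δ-lactone allylsilane; 10 3-chloropropanoyl chloride
Product: 12 (3S,4S,4aR,5S,8aS)-3-acetyl-4-[(tert-butyldimethylsilyl)oxy]-5,8a-dimethyl-5-(prop-2-enoyl)-3,4,4a,5,8,8a-hexahydro-1H-isochromen-1-one, via β-chloroethyl ketone 11 (not isolated)
Conditions: 10 (1.5 equiv), TiCl4 (2.5 equiv), 2,6-di-tert-butylpyridine (0.5 equiv), CH2Cl2, −78 °C; then Et3N (5 equiv), 0 °C to rt
Reagents that add atoms: none
Why: Lewis acid-mediated acylation of the allylsilane (anti SE2′) lets the acylium ion attack C4 on the face opposite the C6–Si bond, i.e. cis to H-3a, while the double bond moves to C5=C6 and silicon leaves, which sets the C4 quaternary centre with the methyl cis to C3; triethylamine then eliminates HCl to unveil the vinyl ketone.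

Step 8
Reactants: 12 vinyl ketone; 13 furan-3-ylboronic acid
Product: 14 (3S,4S,4aR,5S,8aS)-3-acetyl-4-[(tert-butyldimethylsilyl)oxy]-5-[3-(furan-3-yl)propanoyl]-5,8a-dimethyl-3,4,4a,5,8,8a-hexahydro-1H-isochromen-1-one
Conditions: 13 (2.5 equiv), [Rh(cod)OH]2 (3 mol%), 1,4-dioxane/H2O 10:1, 40 °C
Reagents that add atoms: none
Why: Rhodium-catalysed conjugate addition of a boronic acid (Hayashi–Miyaura reaction) to the unhindered vinyl ketone should attach the furan at the terminal carbon, and the base-free conditions spare the lactone, the silyl ether and the α-acyloxy ketone.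

Step 9
Reactants: 14 furyl ketone with ring alkene
Product: 15 (3S,4S,4aR,5S,8aS)-3-acetyl-4-[(tert-butyldimethylsilyl)oxy]-5-[3-(furan-3-yl)propanoyl]-5,8a-dimethyl-3,4,4a,5,6,7,8,8a-octahydro-1H-isochromen-1-one
Conditions: H2 (3 atm), RhCl(PPh3)3 (10 mol%), benzene/EtOH 1:1, 40 °C
Reagents that add atoms: none
Why: Homogeneous hydrogenation with Wilkinson's catalyst should reduce the cis-disubstituted ring alkene (C5=C6) and leave the furan, both ketones and the lactone untouched.

Step 10
Reactants: 15 saturated δ-lactone silyl ether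
Product: 17 (3S,3aR,4S,7aS)-4-[3-(furan-3-yl)propanoyl]-3-[(1S)-1-hydroxy-2-oxopropyl]-4,7a-dimethyl-3a,4,5,6,7,7a-hexahydro-2-benzofuran-1(3H)-one, via desilylated δ-lactone alcohol 16 (not isolated)
Conditions: HF·pyridine, pyridine/THF, 0 °C to rt; then CSA (0.1 equiv), CH2Cl2, rt
Reagents that add atoms: none
Why: HF cleaves the silyl ether, and the freed C3 hydroxyl, held cis to the lactone carbonyl on C7a, should attack it under acid catalysis so that the δ-lactone on O–C1′ isomerises to the more stable cis-fused γ-lactone (translactonisation) with no stereocentre changing.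

Step 11
Reactants: 17 γ-lactone hydroxy ketone
Product: 18 (1S)-1-[(3S,3aR,4S,7aS)-4-[3-(furan-3-yl)propanoyl]-4,7a-dimethyl-1-oxo-1,3,3a,4,5,6,7,7a-octahydro-2-benzofuran-3-yl]-2-oxopropyl acetate (CNP0170401.2)
Conditions: Ac2O (3 equiv), pyridine (5 equiv), DMAP (5 mol%), CH2Cl2, 0 °C
Reagents that add atoms: acetic anhydride, CC(=O)OC(C)=O
Why: Acetylation of the secondary α-hydroxy ketone under mild nucleophilic catalysis at 0 °C should not epimerise C1′ or open the lactone.

Compound list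
1 | (2E)-3-methylpent-2-en-4-yn-1-ol | C#C/C(C)=C/CO | starting material
2 | (2E,4E)-5-[dimethyl(phenyl)silyl]-3-methylpenta-2,4-dien-1-ol | C[Si](C)(c1ccccc1)/C=C/C(C)=C/CO | intermediate
3 | (2E,4E)-5-[dimethyl(phenyl)silyl]-3-methylpenta-2,4-dienal | C[Si](C)(c1ccccc1)/C=C/C(C)=C/C=O | intermediate
4 | 1-hydroxypropan-2-one (hydroxyacetone) | CC(=O)CO | starting material
5 | (3S,4S,5E,7E)-8-[dimethyl(phenyl)silyl]-3,4-dihydroxy-6-methylocta-5,7-dien-2-one | CC(=O)[C@@H](O)[C@@H](O)/C=C(C)/C=C/[Si](C)(C)c1ccccc1 | intermediate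
6 | 2-methylprop-2-enoyl chloride (methacryloyl chloride) | CC(=C)C(=O)Cl | starting material
7 | (3S,4S,5E,7E)-8-[dimethyl(phenyl)silyl]-4-hydroxy-6-methyl-2-oxoocta-5,7-dien-3-yl 2-methylprop-2-enoate | CC(=O)[C@@H](OC(=O)C(C)=C)[C@@H](O)/C=C(C)/C=C/[Si](C)(C)c1ccccc1 | intermediate
8 | (3S,4S,5E,7E)-4-[(tert-butyldimethylsilyl)oxy]-8-[dimethyl(phenyl)silyl]-6-methyl-2-oxoocta-5,7-dien-3-yl 2-methylprop-2-enoate | CC(=O)[C@@H](OC(=O)C(C)=C)[C@@H](O[Si](C)(C)C(C)(C)C)/C=C(C)/C=C/[Si](C)(C)c1ccccc1 | intermediate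
9 | (3S,4S,4aR,7R,8aS)-3-acetyl-4-[(tert-butyldimethylsilyl)oxy]-7-[dimethyl(phenyl)silyl]-5,8a-dimethyl-3,4,4a,7,8,8a-hexahydro-1H-isochromen-1-one (cis-fused; silyl cis to the C4a–C4 bond) | CC(=O)[C@H]1OC(=O)[C@@]2(C)C[C@@H]([Si](C)(C)c3ccccc3)C=C(C)[C@H]2[C@@H]1O[Si](C)(C)C(C)(C)C | intermediate
10 | 3-chloropropanoyl chloride | ClCCC(=O)Cl | starting material
11 | (3S,4S,4aR,5S,8aS)-3-acetyl-4-[(tert-butyldimethylsilyl)oxy]-5-(3-chloropropanoyl)-5,8a-dimethyl-3,4,4a,5,8,8a-hexahydro-1H-isochromen-1-one | CC(=O)[C@H]1OC(=O)[C@@]2(C)CC=C[C@](C)(C(=O)CCCl)[C@H]2[C@@H]1O[Si](C)(C)C(C)(C)C | intermediate (not isolated)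
12 | (3S,4S,4aR,5S,8aS)-3-acetyl-4-[(tert-butyldimethylsilyl)oxy]-5,8a-dimethyl-5-(prop-2-enoyl)-3,4,4a,5,8,8a-hexahydro-1H-isochromen-1-one | CC(=O)[C@H]1OC(=O)[C@@]2(C)CC=C[C@](C)(C(=O)C=C)[C@H]2[C@@H]1O[Si](C)(C)C(C)(C)C | intermediate
13 | furan-3-ylboronic acid | OB(O)c1ccoc1 | starting material
14 | (3S,4S,4aR,5S,8aS)-3-acetyl-4-[(tert-butyldimethylsilyl)oxy]-5-[3-(furan-3-yl)propanoyl]-5,8a-dimethyl-3,4,4a,5,8,8a-hexahydro-1H-isochromen-1-one | CC(=O)[C@H]1OC(=O)[C@@]2(C)CC=C[C@](C)(C(=O)CCc3ccoc3)[C@H]2[C@@H]1O[Si](C)(C)C(C)(C)C | intermediate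
15 | (3S,4S,4aR,5S,8aS)-3-acetyl-4-[(tert-butyldimethylsilyl)oxy]-5-[3-(furan-3-yl)propanoyl]-5,8a-dimethyl-3,4,4a,5,6,7,8,8a-octahydro-1H-isochromen-1-one | CC(=O)[C@H]1OC(=O)[C@@]2(C)CCC[C@](C)(C(=O)CCc3ccoc3)[C@H]2[C@@H]1O[Si](C)(C)C(C)(C)C | intermediate
16 | (3S,4S,4aR,5S,8aS)-3-acetyl-5-[3-(furan-3-yl)propanoyl]-4-hydroxy-5,8a-dimethyl-3,4,4a,5,6,7,8,8a-octahydro-1H-isochromen-1-one | CC(=O)[C@H]1OC(=O)[C@@]2(C)CCC[C@](C)(C(=O)CCc3ccoc3)[C@H]2[C@@H]1O | intermediate (not isolated)
17 | (3S,3aR,4S,7aS)-4-[3-(furan-3-yl)propanoyl]-3-[(1S)-1-hydroxy-2-oxopropyl]-4,7a-dimethyl-3a,4,5,6,7,7a-hexahydro-2-benzofuran-1(3H)-one | O[C@H](C(C)=O)[C@H]1OC(=O)[C@@]2(C)CCC[C@](C)(C(=O)CCc3ccoc3)[C@@H]12 | intermediate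
18 | (1S)-1-[(3S,3aR,4S,7aS)-4-[3-(furan-3-yl)propanoyl]-4,7a-dimethyl-1-oxo-1,3,3a,4,5,6,7,7a-octahydro-2-benzofuran-3-yl]-2-oxopropyl acetate (CNP0170401.2) | CC(=O)O[C@H](C(C)=O)[C@H]1OC(=O)[C@@]2(C)CCC[C@](C)(C(=O)CCc3ccoc3)[C@@H]12 | target

Total step count: 11. Longest linear sequence: 11 steps (from 1).

Steps most likely to fail

Step 6. The ester tether reacts only at high temperature, where exo (trans-fused) closure, addition to the other diene face and radical polymerisation of the methacrylate can erode the selectivity. The fallback replaces the methacrylate by a doubly activated Z dienophile whose second carbonyl is removed afterwards; it sets out from 5 and returns at 9. Citraconic anhydride is opened by allyl alcohol at the less hindered carbonyl to give (2Z)-2-methyl-4-oxo-4-(prop-2-en-1-yloxy)but-2-enoic acid F1. Steglich esterification (DCC, DMAP) of the ketone-flanked hydroxyl of 5 gives the mixed citraconate diester F2, and TBSOTf/2,6-lutidine the silyl ether F3. The maleate-type dienophile should cyclise near 110 °C with both carbonyls endo, giving the cis-fused cycloadduct allyl ester F4 (ester on C7, cis to C1 and to silicon). Pd(PPh3)4/morpholine frees the carboxylic acid F5, which is converted (DCC, N-hydroxypyridine-2-thione) into the thiohydroxamate ester F6 and reduced (t-BuSH, visible light; Barton decarboxylation) to 9.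

Step 3. With a conjugated, β-branched aldehyde the proline-catalysed aldol may be slow and give poor anti/syn and enantiomer ratios, and the differentiation of the two hydroxyls that follows (step 4) can suffer from acyl migration. The fallback sets both centres with an auxiliary and brings in the ester by displacement, so no hydroxyl differentiation is needed; it sets out from 3 and returns at 8. Boron aldol reaction (Bu2BOTf, i-Pr2NEt, CH2Cl2, −78 °C) of commercial (4R)-4-benzyl-3-(chloroacetyl)-1,3-oxazolidin-2-one with 3 should give the syn chlorohydrin imide F7. Me3Al/MeNHOMe·HCl gives the Weinreb amide F8, TBSOTf the silyl ether F9, and MeMgBr the α-chloro methyl ketone F10. Caesium methacrylate (methacrylic acid, Cs2CO3, DMF) then displaces chloride with inversion to give 8.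

Step 7. The acylium ion must attack a carbon next to the ring fusion; protodesilylation by adventitious HCl, loss of the TBS ether under TiCl4 and polymerisation of the vinyl ketone may compete. The fallback uses an aldehyde electrophile under a milder Lewis acid and carries the furan in directly; it sets out from 9 and returns at 14. 3-(Furan-3-yl)propanal F11 is made from 3-bromofuran and allyl alcohol (Pd(OAc)2, NaHCO3, Bu4NCl, DMF; Heck reaction with isomerisation). Hosomi–Sakurai addition of 9 to F11 (BF3·OEt2, CH2Cl2, −78 °C) should give the homoallylic alcohol F12 by the same anti SE2′ course, and Dess–Martin periodinane oxidises it to 14.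

Further compounds
F1 | step 6 | (2Z)-2-methyl-4-oxo-4-(prop-2-en-1-yloxy)but-2-enoic acid | OC(=O)/C(C)=C\C(=O)OCC=C
F2 | step 6 | (3S,4S,5E,7E)-8-[dimethyl(phenyl)silyl]-4-hydroxy-6-methyl-2-oxoocta-5,7-dien-3-yl prop-2-en-1-yl (2Z)-2-methylbut-2-enedioate | CC(=O)[C@@H](OC(=O)/C(C)=C\C(=O)OCC=C)[C@@H](O)/C=C(C)/C=C/[Si](C)(C)c1ccccc1
F3 | step 6 | tert-butyldimethylsilyl ether of F2 at the C4 hydroxyl | CC(=O)[C@@H](OC(=O)/C(C)=C\C(=O)OCC=C)[C@@H](O[Si](C)(C)C(C)(C)C)/C=C(C)/C=C/[Si](C)(C)c1ccccc1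
F4 | step 6 | prop-2-en-1-yl 3-acetyl-4-[(tert-butyldimethylsilyl)oxy]-7-[dimethyl(phenyl)silyl]-5,8a-dimethyl-1-oxo-3,4,4a,7,8,8a-hexahydro-1H-isochromene-8-carboxylate (ring stereocentres as in 9; ester cis to the lactone carbonyl and to silicon) | CC(=O)[C@H]1OC(=O)[C@@]2(C)[C@@H](C(=O)OCC=C)[C@@H]([Si](C)(C)c3ccccc3)C=C(C)[C@H]2[C@@H]1O[Si](C)(C)C(C)(C)C
F5 | step 6 | carboxylic acid from F4 (8-carboxylic acid) | CC(=O)[C@H]1OC(=O)[C@@]2(C)[C@@H](C(=O)O)[C@@H]([Si](C)(C)c3ccccc3)C=C(C)[C@H]2[C@@H]1O[Si](C)(C)C(C)(C)C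
F6 | step 6 | 2-thioxopyridin-1(2H)-yl ester of F5 (thiohydroxamate ester) | CC(=O)[C@H]1OC(=O)[C@@]2(C)[C@@H](C(=O)ON4C=CC=CC4=S)[C@@H]([Si](C)(C)c3ccccc3)C=C(C)[C@H]2[C@@H]1O[Si](C)(C)C(C)(C)C
F7 | step 3 | (4R)-4-benzyl-3-[(2R,3S,4E,6E)-2-chloro-7-[dimethyl(phenyl)silyl]-3-hydroxy-5-methylhepta-4,6-dienoyl]-1,3-oxazolidin-2-one | O=C(N1[C@H](Cc2ccccc2)COC1=O)[C@H](Cl)[C@@H](O)/C=C(C)/C=C/[Si](C)(C)c1ccccc1
F8 | step 3 | (2R,3S,4E,6E)-2-chloro-7-[dimethyl(phenyl)silyl]-3-hydroxy-N-methoxy-N,5-dimethylhepta-4,6-dienamide | CON(C)C(=O)[C@H](Cl)[C@@H](O)/C=C(C)/C=C/[Si](C)(C)c1ccccc1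
F9 | step 3 | (2R,3S,4E,6E)-3-[(tert-butyldimethylsilyl)oxy]-2-chloro-7-[dimethyl(phenyl)silyl]-N-methoxy-N,5-dimethylhepta-4,6-dienamide | CON(C)C(=O)[C@H](Cl)[C@@H](O[Si](C)(C)C(C)(C)C)/C=C(C)/C=C/[Si](C)(C)c1ccccc1
F10 | step 3 | (3R,4S,5E,7E)-4-[(tert-butyldimethylsilyl)oxy]-3-chloro-8-[dimethyl(phenyl)silyl]-6-methylocta-5,7-dien-2-one | CC(=O)[C@H](Cl)[C@@H](O[Si](C)(C)C(C)(C)C)/C=C(C)/C=C/[Si](C)(C)c1ccccc1
F11 | step 7 | 3-(furan-3-yl)propanal | O=CCCc1ccoc1
F12 | step 7 | (3S,4S,4aR,5S,8aS)-3-acetyl-4-[(tert-butyldimethylsilyl)oxy]-5-[3-(furan-3-yl)-1-hydroxypropyl]-5,8a-dimethyl-3,4,4a,5,8,8a-hexahydro-1H-isochromen-1-one (both carbinol epimers) | CC(=O)[C@H]1OC(=O)[C@@]2(C)CC=C[C@](C)(C(O)CCc3ccoc3)[C@H]2[C@@H]1O[Si](C)(C)C(C)(C)C
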